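**A missing share.** In larch, the flask asked about, G could not grow from X that had gone: cX read 0.7 % at 25.0 h, yet 69.9 % of the charge lay in neither X nor G. Turned round, the question was this: for removal or heat to be useless, that missing share had to be a dead drain on G.

all flasks: X 0.19 M; temperature 20 °C

| run | Z | E | remark | time | volume of the second phase over the first |
|---|---|---|---|---|---|
| larch | 1.5 equiv | 10 mol% | the very flask that is asked about, followed so far |  |  |
| birch | 1.5 equiv | 5 mol% | run made earlier |  |  |
| flask | 1.50 equiv | 10 mol% |  | 25 h | 1.0 |

| run | time / h | G / % | X / % |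
|---|---|---|---|
| larch | 2.00 | 21.9 | 47.9 |
| larch | 3.00 | 24.8 | 33.7 |
| larch | 6.00 | 27.1 | 11.4 |
| larch | 10.0 | 30.7 | 4.3 |
| larch | 15.0 | 30.6 | 2.3 |
| larch | 25.0 | 29.4 | 0.7 |
| birch | 0.167 | 0.6 | 98.5 |
| birch | 0.500 | 6.9 | 91.5 |
| birch | 0.833 | 8.9 | 85.7 |
| birch | 1.33 | 12.8 | 78.6 |
| birch | 2.00 | 14.4 | 70.1 |
| birch | 2.50 | 14.8 | 63.5 |

(each reading ± 1 percentage point)

- south-east: at 25 h add X, 50.0 % of the amount charged, then wait 8.0 h
- north-west: at 25 h raise the temperature by 10 K, then wait 8.0 h
- south-west: at 25 h take out 90 % of the G then present, then wait 8.0 h
- north: change nothing and wait 8.0 h more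

- G, in percent of the X first charged, at 25 h
- what to do for the largest gain in G; "none" if nothing gains more than 2 percentage points (south-east / north-west / south-west / north / none)
- G present, with what was taken out counted in, in percent of the X first charged, after south-east
- G present, with what was taken out counted in, in percent of the X first charged, after north-west

- charges count per volume of the first phase; a concentration in a rate is the amount of a species over the volume of its own phase; every rate counts per litre of the first phase
- G taken out counts as made
- what was read earlier has a scatter of 1 percentage point, one standard deviation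
- the earlier runs hold the two phases in the same ratio of volumes as the flask asked about
- the earlier runs do not show what temperature does; that part of a forecast is a guess
- additions bring no volume worth counting

**Drain test.** Between 2.00 h and 3.00 h the missing share grew at 0.484 h⁻¹ per unit of G. Kept up from 10.0 h to 25.0 h, that drain leaves 0.0703 % of the G, but larch read 30.7 % and then 29.4 %, far more than that share of the first reading. The missing share over cG read 1.38 at 2.00 h, then 2.12, 2.19 and 2.38 late. The readings did not exclude a direct branch from X, but I committed to a split at rest (thermodynamic control), with the split ratio s, the late missing share over cG, read as 2.23. In my reckoning for larch, cG is then whatever is not X, divided by one plus s, which gave me 30.7 % at 25 h.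

**Options reckoned.** In larch, by my reckoning, taking out 90 % of the G and letting the split re-form gained 20 percentage points. By the same reckoning added X, even fully converted, gained 15 points, less than that. Heat was a guess: it had to bring s down to 1.03, about half of its value, to beat removal. I chose south-west.

**The forecast.** It gave 30.2 %, south-east, 35 % and 30.4 %, holding that “Heating or removing G has almost no X left to act on”. My ranking differed.

**Result.** The flask gave 30.0 % at 25 h; south-east gave 33.6 %, and north-west won with 52.5 %, a gain of 22 points.

    E + Z ⇌ J + D (K = 11.9, k = 0.375 L mol⁻¹ min⁻¹, Ea = 62.0 kJ mol⁻¹, ΔH = −34.0 kJ mol⁻¹)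
    X + J → G + E (k = 0.816 L mol⁻¹ min⁻¹, Ea = 61.0 kJ mol⁻¹)
    G ⇌ L (K = 2.07, k = 0.0249 min⁻¹, Ea = 79.0 kJ mol⁻¹, ΔH = −78.0 kJ mol⁻¹)
    G + E → Q (k = 0.0754 L mol⁻¹ min⁻¹, Ea = 75.0 kJ mol⁻¹)
    (constants at 20 °C)

By that step alone, G and L relax with a half-life of 0.313 h, short against 25 h. Read the same way, as all that is not G over G, 52.5 % of G puts the ratio at 0.905 after heating, below my bar of 1.03. The neighbour with 2.5 mol% of E kept 25 % of its X, so s gives 23.2 % of G there, and it held 23.9 %.

The readings were computed from invented constants.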